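If Z turns E into L at a pace that does not depend on [E], halving the charge halves the time needed to use it up, and the meeting on this flask began from that supposition.

- noon: E 0.18 M; Z 8.1 µM; J 16 µM; run made earlier
- flask: E 0.090 M; Z 8.1 µM; J 16 µM; time 2.5 h

noon run (percent of the E charged)

| time / min | L / % |
|---|---|
| 4.00 | 8.5 |
| 6.00 | 11.6 |
| 8.00 | 14.6 |
| 12.0 | 22.1 |
| 20.0 | 33.3 |
| 30.0 | 41.2 |
| 50.0 | 51.5 |

(scatter of a reading: 1 percentage point)

1. time, not beyond 2.5 h, at which the flask holds most L
2. the amount of L, in percent of the E charged, at that time



The first speaker read the pace from the noon run: 22.1% of the E had become L after 12.0 min, so 3.31 mM min⁻¹. She took over this pace for the flask, since [Z] and [J] are the same in both. She then defined the clearing time, 27.1 min, as the [E] charged divided by that pace. This picture is zero-order in E, and she took it as a rough scale of time, not as a law for the whole noon run. Even so, the flask's clearing time is shorter than the 2.5 h allowed. The noon run also bent: at 50.0 min it read 51.5%, less than the 92.1% its early pace gives. So she expected L in the flask to level off before the end, without naming a percentage, and she left open whether it would then hold or fall.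

The maker of the forecast disagreed, holding that “Halving E leaves percent conversion unchanged if the reaction is truly first-order”, and the forecast put the maximum at 2.5 h, with 72% of L.

The flask holds most L at 1.03 h, namely 70.0%, which is 2.28 clearing times, and by 2.50 h L has fallen to 62.4%.

    E + Z ⇌ Q (K = 44.0 M⁻¹, k = 37000 M⁻¹ min⁻¹)
    Q ⇌ Z + L (K = 0.170 M, k = 610 min⁻¹)
    Z + J ⇌ G (K = 70000 M⁻¹, k = 3400 M⁻¹ min⁻¹)
    E + L → X (k = 0.120 M⁻¹ min⁻¹)

The neighbouring flask is charged with 0.22 M of E, all else held, so its clearing time is 66.4 min. That is longer than the flask's 27.1 min, yet shorter than the 2.5 h allowed. Its best is 49.2%, lower than the flask's 70.0%. At 2.50 h the neighbouring flask holds 42.4% as L and more, 52.8%, as X, with 4.83% of its E still free.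

All runs were computed on assumed constants, noise included.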